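Count the protic impurity first, in turnovers of starting material.

| flask | starting material | partner | protic impurity | remark | time |
|---|---|---|---|---|---|
| Friday's | 0.050 M | 0.10 M (fed, over 50 min) | 7 mM | run made earlier |  |
| Thursday's | 0.050 M | 0.10 M (fed, over 50 min) | 11 mM | run made earlier |  |
| Wednesday's | 0.050 M | 0.15 M (fed, over 50 min) | 5 mM | run made earlier |  |
| flask | 0.050 M | 0.100 M (fed, over 50 min) | 5.00 mM |  | 2.0 d |

- Friday's (time / h: open intermediate / %, target / %): 1.00: 10.1, 1.1; 3.00: 13.6, 4.3; 12.0: 11.4, 22.0; 40.0: 7.2, 40.4
- Thursday's (time / h: open intermediate / %, target / %): 1.00: 9.1, 1.5; 3.00: 13.7, 4.5; 12.0: 11.2, 20.6; 40.0: 7.2, 33.5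
- Wednesday's (time / h: open intermediate / %, target / %): 1.00: 10.1, 0; 3.00: 12.9, 6.9; 12.0: 10.7, 29.0; 40.0: 8.6, 46.6

(standard deviation of a reading: 1 percentage point)

1. time, not beyond 2.0 d, at which the flask holds most open intermediate
2. the amount of open intermediate, in percent of the starting material charged, at that time
3. earliest time at which at least nineteen twentieths of that best amount are there, in d
4. latest time at which they still are, in d

1. I assumed that each molecule of protic impurity takes one molecule of starting material out of play, with the impurity as limiting reagent. Impurity charge over starting material charge gave 10.0% for the flask, 14.0% for Friday's run and 22.0% for Thursday's. I named this the quench share, the part of the charge lost to impurity.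

2. Friday's and Thursday's runs had the same partner charge, so I tested the share on them. At 40.0 h, open intermediate plus target differed by 6.9 percentage points, and the shares by 8 points, with a scatter of 1 point on each reading.

3. I then took the open ratio: open intermediate over what remained after subtracting the share, open intermediate and target. At 3.00 h those two runs averaged 0.214.

4. With that ratio and their mean target, the flask's open intermediate came to 15.1%, my figure for its best amount.

5. The weak link was a ratio resting on few readings. The 12.0 h readings gave 0.230, and the mean of both ratios raised my figure to 15.6%.

The forecast, saying “I can't pin down the mechanism, so I'll read empirically”, gave 0.13 d, 13.6%, 0.085 d and 0.21 d, so its best amount differed from my 15.6%.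

The flask gave its best amount of open intermediate, 15.4%, at 0.164 d, and held the asked share of that amount from 0.0998 d to 0.291 d.

    starting material ⇌ open intermediate (K = 0.360, k = 0.00230 min⁻¹)
    partner → second intermediate (k = 0.00190 min⁻¹)
    open intermediate + second intermediate → target (k = 0.250 M⁻¹ min⁻¹)
    2 second intermediate → homo product (k = 0.420 M⁻¹ min⁻¹)
    starting material + protic impurity → quenched substrate (k = 0.400 M⁻¹ min⁻¹)
    open intermediate → side product (k = 6.20 × 10⁻⁴ min⁻¹)

The flask held 9.74% quenched substrate at its best time and 10.0% at 2.00 d, against a quench share of 10.0%. The neighbouring flask, charged with 0.17 M of partner, had the same impurity and starting material charges, so I reckoned the same 10.0% for it. At 2.00 d it held 10.0% quenched substrate, while starting material, target, side product and open intermediate summed to 90.0%. Its target stood at 49.1%, and its best amount of open intermediate was 14.0%, lower than the flask's.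

The numbers in the tables were computed with constants of no real substance.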